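Remark on the chemistry: 2,4,6-trimethoxyphenol, 2-fluoro-4,6-dimethoxybenzaldehyde, 4-fluoro-2,6-dimethoxybenzaldehyde and 4-hydroxy-6-methyl-2-pyrone are taken to be catalogue compounds.

## Structural features

The target is a linear pentaphlorethol, C30H22O15: five benzene rings (A to E) joined only by four diaryl ether oxygens and carrying eleven free phenolic hydroxyls. It has no stereocentre and no double-bond geometry, so the whole problem is one of regiochemistry. In each ring C-1 is the carbon bearing the ether oxygen on the ring-A side (for ring A, its only ether oxygen); the links are A C-1–O–B C-1, B C-6–O–C C-1, C C-4–O–D C-1 and D C-6–O–E C-1. Ring A is a plain 3,5-dihydroxyphenyl group, whereas rings B to E each carry four oxygens in a 1,2,3,5 array, so the ether carbons B C-1, C C-1, D C-1 and E C-1 all lie between two oxygenated carbons. The free undecaphenol is very electron-rich, air-sensitive (most of all as a phenoxide) and hard to chromatograph, so every hydroxyl should stay masked until the last step; the diaryl ether bonds themselves tolerate acid, base and Lewis acids. The real difficulty is forming four ethers between electron-rich, ortho-flanked rings that carry no activating group in the target. The worst is A–O–B: B C-1 is doubly flanked, and ring A has oxygens only meta to its ether carbon, so it offers no ortho or para position where a removable acceptor could later become an oxygen. The key step uses exactly this all-meta pattern: A C-1, C-2, C-3, C-4, C-5 and C-6 map onto C-4, C-3, C-2, the methyl carbon, C-6 and C-5 of a 4-aryloxy-6-methyl-2-pyrone, so ring A can be carried as a pyrone on the B C-1 oxygen and closed by forming the A C-3–A C-4 bond.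

## Logic of the disconnections

18 is first traced to 17 by cutting nine aryl O–CH3 bonds. The free polyphenol cannot be carried through strong base, peracid or hot carbonate, and methyl is the one mask that arrives ready-made in the building blocks and survives all of these. The gain is that every earlier intermediate is a neutral, chromatographable ether. The demand is one exhaustive ether cleavage that leaves the four diaryl ether bonds untouched.

17 is traced to 15 by cutting the A C-3–A C-4 bond and tying the A C-3 carbon, as a lactone carbonyl, to the oxygen on A C-5. The cut is made here because ring A cannot be an SNAr partner and B C-1 is doubly flanked, so a direct aryl coupling would be the hardest bond of the molecule. The gain is one carbocycle fewer and an A–O–B bond that has become a vinylogous ester bond. The demand is a base-induced opening and carbocyclic re-closure that keeps the aryloxy group in place.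

15 is cut at the bond between the B C-1 oxygen and C-4 of the heterocycle, giving 12 and 14; 14 comes from 13 by exchange of the C-4 hydroxyl for bromide. C-4 is the unhindered β-carbon of an unsaturated lactone, so the steric burden lies on the nucleophile only. The gain is a six-carbon ring-A precursor made in one step from a commodity compound. The demand is that the phenoxide of 12 adds at C-4 and not at the lactone carbonyl, which a good leaving group at C-4 favours.

12 is traced to 10 by replacing the B C-1–O bond with a B C-1–CHO bond, and 10 is cut at the B C-6–O bond into 9 and 2. The formyl group serves twice: it activates the neighbouring fluoride for displacement and is the latent B C-1 hydroxyl. Ring B thus arrives complete with both methoxy groups. The demand is an SNAr between a di-ortho-methoxy phenoxide and a fluoride ortho to formyl, then a Baeyer–Villiger oxidation with aryl migration.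

9 is traced to 7 (C C-1–O to C C-1–CHO), and 7 is cut at the C C-4–O bond into 5 and 6. Here the fluoride must be para to the formyl group, because C C-4 has hydrogen neighbours and C C-1 lies between the two methoxy groups. The gain is ring C in one coupling; the demand is SNAr on a fluoroarene whose acceptor is weakened by two ortho donors.

5 is traced to 3 (D C-1–O to D C-1–CHO), and 3 is cut at the D C-6–O bond into 1 and 2, so that 2 is used twice. Each oxidation unveils exactly the hydroxyl that attacks next, so the chain grows from ring E to ring B with no hydroxyl to protect, differentiate or re-methylate. A pairing in which both partners carry a formyl group would give two phenols per oxidation and was set aside for that reason.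

## Other disconnections considered

Alternative 1: The cut is the B C-3–B C-4 bond. Ring B is unravelled to the 4-hydroxy-4-(1-methoxyethenyl)cyclobutenone A2, in which the CDE aryloxy group already sits on the carbon that becomes B C-6. Heating A2 in toluene or xylene should open the four-membered ring to a dienylketene whose ketene carbon closes onto the vinyl CH2 carbon (6π-electrocyclisation); tautomerisation would give the hydroquinone A1 with free B C-1 and B C-4 hydroxyls.
- In its favour: the conditions are neutral and thermal, with no anion that could expel an aryloxide. The fully oxygenated ring B, including the flanked B C-1 oxygen, is built with its pattern fixed by the cyclobutenone. The ring C oxygen is attached at a vinylogous ester carbon, the same easy addition–elimination as in step 8.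
- Where it is equal or better: on mildness of the ring-forming event it is the better plan. Mechanistically the two closures are the same dienylketene cyclisation, so they are equals there.
- Against it: A1 has two free hydroxyls that must be told apart. Ring A must still be joined to the doubly flanked B C-1 oxygen by a hindered aryl coupling, the very bond that 15 makes without one. A2 needs a costly semisquarate, the doubly flanked phenoxide of ring C as nucleophile and a regioselective addition of 1-methoxyvinyllithium (CH2=C(OMe)Li).
- Step economy: the chosen plan is estimated to be shorter by three or four operations.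

Alternative 2: Six aryl C–O bonds are cut at once (B C-4, C C-2, C C-6, D C-4, E C-2, E C-6), each back to an aryl–CHO bond in the hexa-aldehyde A4, whose four ether links would themselves come from formyl-activated SNAr. Forward, buffered mCPBA would oxidise all six formyl groups by Baeyer–Villiger aryl migration and the six formates would be methanolysed to the hexaphenol A3.
- In its favour: every formyl group serves twice.
- Where it is equal or better: rings C and E, with two formyl groups ortho to the fluoride, are much stronger SNAr electrophiles than 2 and 6, so it is better on activation. There is one oxidation stage instead of three. Only five methyl ethers remain to be cleaved instead of nine. The A–O–B junction is reached by an unhindered 3,5-dimethoxyphenoxide attacking a ring B fluoride para to formyl, an equally valid answer to the hindrance problem.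
- Against it: six oxidations must all proceed with aryl migration on one molecule. The bis-formyl rings are electron-poor at their first oxidation, so hydride migration to carboxylic acids competes. A3 would be set free with peracid still present. Rings B and D need units with fluoride next to a hydroxyl, whose phenoxide switches that fluoride off, so protection cycles return.
- Step economy: possibly equal or slightly shorter, but it stakes the route on a sixfold transformation, whereas the chosen plan spreads three single oxidations over purifiable intermediates.

Alternative 3: The cut is the D C-2–D C-3 bond. Ring D is unravelled to the 3,4-bis(aryloxy)-6-methyl-2-pyrone A6, with the ABC aryloxy group on C-3 and the ring E aryloxy group on C-4. The forward key step is the same LiN(SiMe3)2-induced opening and recyclisation as in the chosen plan, giving A5 with free D C-2 and D C-4 hydroxyls.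
- Where it is equal or better: it is convergent, since an ABC phenol and a ring E phenol meet on a small core, so it is better on longest linear sequence. The mechanism is identical, so the two are equal there. Both flanked ether carbons of ring D are set up off the arene.
- Against it: pyrone C-3 is a nucleophilic enol carbon, so its C–O bond cannot be made by addition–elimination. It would need a carbene O–H insertion or a de novo pyrone synthesis. The C-4 substitution then sets a doubly flanked 2,4,6-trimethoxyphenoxide against a centre crowded by the C-3 aryloxy group. The opened intermediate is a disubstituted aryloxyketene and the closing ring carries two adjacent aryloxy groups, so closure is slower and loss of the C-4 aryloxide has more time. The A–O–B junction stays unsolved inside the ABC fragment.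
- Structural fit: the chosen plan places the pyrone on the one ring whose pattern, with no oxygen at C-2 or C-6, maps onto a pyrone available in one step.

Key step: step 9

## Route

Step 1
Reactants: 1 2,4,6-trimethoxyphenol; 2 2-fluoro-4,6-dimethoxybenzaldehyde
Product: 3 4,6-dimethoxy-2-(2,4,6-trimethoxyphenoxy)benzaldehyde (DE aldehyde)
Conditions: Cs2CO3 (1.5 equiv), DMSO, 110 °C, Ar
Reagents that add atoms: none
Why: Nucleophilic aromatic substitution (SNAr): the caesium phenoxide of 1 adds to the fluoride-bearing carbon ortho to the formyl group of 2, whose oxygen takes up the charge of the Meisenheimer adduct. Both methoxy groups of 2 are meta to the attacked carbon and do not oppose the addition, and fluoride is the best leaving group for a rate-limiting addition.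

Step 2
Reactants: 3 DE aldehyde
Product: 5 2,4-dimethoxy-6-(2,4,6-trimethoxyphenoxy)phenol (DE phenol), via DE aryl formate 4 (not isolated)
Conditions: mCPBA (1.3 equiv), CH2Cl2, 0 °C → rt; aq. Na2S2O3 wash; then K2CO3 (0.2 equiv), MeOH, Ar, rt
Reagents that add atoms: mCPBA, OOC(=O)c1cccc(Cl)c1
Why: Baeyer–Villiger (Dakin-type) oxidation: the 2,4,6-trioxygenated aryl group migrates far faster than hydride, giving formate 4. The formate is methanolysed only after excess peracid has been destroyed, so the electron-rich phenol never meets the oxidant.

Step 3
Reactants: 5 DE phenol; 6 4-fluoro-2,6-dimethoxybenzaldehyde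
Product: 7 4-[2,4-dimethoxy-6-(2,4,6-trimethoxyphenoxy)phenoxy]-2,6-dimethoxybenzaldehyde (CDE aldehyde)
Conditions: Cs2CO3 (1.5 equiv), DMSO, 120 °C, Ar
Reagents that add atoms: none
Why: SNAr at the fluoride para to the formyl group of 6: the attacked carbon has only hydrogen neighbours, so the flanked phenoxide of 5 can approach. The methoxy groups are meta to the reacting carbon and the para formyl group stabilises the anionic adduct.

Step 4
Reactants: 7 CDE aldehyde
Product: 9 4-[2,4-dimethoxy-6-(2,4,6-trimethoxyphenoxy)phenoxy]-2,6-dimethoxyphenol (CDE phenol), via CDE aryl formate 8 (not isolated)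
Conditions: mCPBA (1.3 equiv), CH2Cl2, 0 °C → rt; aq. Na2S2O3 wash; then K2CO3 (0.2 equiv), MeOH, Ar, rt
Reagents that add atoms: mCPBA, OOC(=O)c1cccc(Cl)c1
Why: Baeyer–Villiger (Dakin-type) oxidation of a 2,6-dimethoxy-4-aryloxybenzaldehyde: the trioxygenated aryl group migrates and the formate 8 is cleaved by methanolysis after the peracid is quenched. The product hydroxyl sits at C C-1 between the two methoxy groups.

Step 5
Reactants: 9 CDE phenol; 2 2-fluoro-4,6-dimethoxybenzaldehyde
Product: 10 2-{4-[2,4-dimethoxy-6-(2,4,6-trimethoxyphenoxy)phenoxy]-2,6-dimethoxyphenoxy}-4,6-dimethoxybenzaldehyde (BCDE aldehyde)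
Conditions: Cs2CO3 (2 equiv), DMSO, 120 °C, Ar
Reagents that add atoms: none
Why: SNAr as in step 1, now with a di-ortho-methoxy phenoxide. Addition–elimination tolerates ortho substituents because the nucleophile approaches perpendicular to the ring plane, and the attacked carbon of 2 has one hydrogen neighbour.

Step 6
Reactants: 10 BCDE aldehyde
Product: 12 2-{4-[2,4-dimethoxy-6-(2,4,6-trimethoxyphenoxy)phenoxy]-2,6-dimethoxyphenoxy}-4,6-dimethoxyphenol (BCDE phenol), via BCDE aryl formate 11 (not isolated)
Conditions: mCPBA (1.2 equiv), CH2Cl2, 0 °C → rt; aq. Na2S2O3 wash; then K2CO3 (0.2 equiv), MeOH, Ar, rt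
Reagents that add atoms: mCPBA, OOC(=O)c1cccc(Cl)c1
Why: Baeyer–Villiger (Dakin-type) oxidation with migration of the electron-rich ring B aryl group, then methanolysis of formate 11. The peracid is kept near one equivalent and cold, because the other three rings are electron-rich arenes.

Step 7
Reactants: 13 4-hydroxy-6-methyl-2H-pyran-2-one
Product: 14 4-bromo-6-methyl-2H-pyran-2-one
Conditions: n-Bu4NBr (1.2 equiv), P2O5 (2.5 equiv), toluene, 100 °C
Reagents that add atoms: tetrabutylammonium bromide, [Br-].CCCC[N+](CCCC)(CCCC)CCCC
Why: Deoxybromination of a vinylogous acid: P2O5 activates the C-4 oxygen in situ and bromide substitutes at C-4 by addition–elimination. This is a known preparation of this bromide.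

Step 8
Reactants: 12 BCDE phenol; 14 4-bromo-6-methyl-2H-pyran-2-one
Product: 15 4-(2-{4-[2,4-dimethoxy-6-(2,4,6-trimethoxyphenoxy)phenoxy]-2,6-dimethoxyphenoxy}-4,6-dimethoxyphenoxy)-6-methyl-2H-pyran-2-one
Conditions: K2CO3 (1.5 equiv), MeCN, 60 °C, Ar
Reagents that add atoms: none
Why: Addition–elimination (vinylogous acyl substitution) at C-4 of the 2-pyrone: the phenoxide of 12 adds to the unhindered β-carbon of the unsaturated lactone and the resulting lactone enolate expels bromide. Hindrance lies on the nucleophile only, and the B C-1 oxygen is thereby joined to all six carbons of the future ring A.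

Step 9
Reactants: 15 4-(BCDE aryloxy)-6-methyl-2H-pyran-2-one
Product: 17 5-(2-{4-[2,4-dimethoxy-6-(2,4,6-trimethoxyphenoxy)phenoxy]-2,6-dimethoxyphenoxy}-4,6-dimethoxyphenoxy)benzene-1,3-diol (nonamethyl pentamer resorcinol), via dienylketene lithium enolate 16 (not isolated)
Conditions: LiN(SiMe3)2 (3.5 equiv), THF (0.02 M), −78 °C then 65 °C, Ar; AcOH quench
Reagents that add atoms: none
Why: LiN(SiMe3)2 removes a proton from the 6-methyl group (the thermodynamic site; any lithiation at C-3 is reversible under amide-base conditions) to give a trienolate delocalised through C-5 and C-3 onto the lactone carbonyl. On warming, the C-3 enolate terminus expels the ring oxygen as an enolate oxygen (E1cB opening of the lactone), giving the dienylketene enolate 16, whose central double bond keeps the cis geometry imposed by the ring. The methylene carbon derived from the methyl group then bonds to the ketene carbon, the former lactone carbonyl: ring A closes in a six-membered mode, as a thermally allowed 6π-electrocyclisation of the dienylketene or, equivalently, a Claisen-type C-acylation of the enolate, forming the A C-4–A C-3 bond. Tautomerisation of the cyclohexadienone and deprotonation give the dilithium resorcinolate of 17, an aromatic sink that makes the sequence irreversible. The closest known reaction type is the base-induced opening and Claisen recyclisation of 4-methoxy-6-methyl-2-pyrone to phloroglucinol monomethyl ether, and the ring-closing event is shared with cyclobutenone-based benzannulations. No stereocentre is formed. The selectivity needed is closure at carbon with the C-4 aryloxy group retained: closure at oxygen merely regenerates the lithiated pyrone, the silylamide is too hindered to add at C-4, direct loss of aryloxide from the trienolate would require a cyclic allene, and high dilution disfavours attack of one anion on C-4 of another molecule. The nine methyl ethers and four diaryl ethers offer the base no acidic hydrogen and no electrophilic site.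

Step 10
Reactants: 17 nonamethyl pentamer resorcinol
Product: 18 5-(2-{4-[2,4-dihydroxy-6-(2,4,6-trihydroxyphenoxy)phenoxy]-2,6-dihydroxyphenoxy}-4,6-dihydroxyphenoxy)benzene-1,3-diol (CNP0018313.0)
Conditions: BBr3 (20 equiv), CH2Cl2, −78 °C → rt, Ar; MeOH then H2O, 0 °C; isolation under Ar
Reagents that add atoms: none
Why: Lewis-acid ether cleavage: each methoxy oxygen binds BBr3 and bromide attacks the methyl carbon (SN2), releasing bromomethane. The diaryl ether C–O bonds are on sp2 carbon and are not cleaved, and aqueous methanol work-up frees the eleven phenols from boron.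

## Compound list

1 | 2,4,6-trimethoxyphenol | COc1cc(OC)c(O)c(OC)c1 | starting material
2 | 2-fluoro-4,6-dimethoxybenzaldehyde | COc1cc(F)c(C=O)c(OC)c1 | starting material
3 | 4,6-dimethoxy-2-(2,4,6-trimethoxyphenoxy)benzaldehyde (DE aldehyde) | COc1cc(OC)c(Oc2cc(OC)cc(OC)c2C=O)c(OC)c1 | intermediate
4 | 2,4-dimethoxy-6-(2,4,6-trimethoxyphenoxy)phenyl formate (DE aryl formate, not isolated) | COc1cc(OC)c(Oc2cc(OC)cc(OC)c2OC=O)c(OC)c1 | intermediate
5 | 2,4-dimethoxy-6-(2,4,6-trimethoxyphenoxy)phenol (DE phenol) | COc1cc(OC)c(Oc2cc(OC)cc(OC)c2O)c(OC)c1 | intermediate
6 | 4-fluoro-2,6-dimethoxybenzaldehyde | COc1cc(F)cc(OC)c1C=O | starting material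
7 | 4-[2,4-dimethoxy-6-(2,4,6-trimethoxyphenoxy)phenoxy]-2,6-dimethoxybenzaldehyde (CDE aldehyde) | COc1cc(OC)c(Oc2cc(OC)cc(OC)c2Oc2cc(OC)c(C=O)c(OC)c2)c(OC)c1 | intermediate
8 | 4-[2,4-dimethoxy-6-(2,4,6-trimethoxyphenoxy)phenoxy]-2,6-dimethoxyphenyl formate (CDE aryl formate, not isolated) | COc1cc(OC)c(Oc2cc(OC)cc(OC)c2Oc2cc(OC)c(OC=O)c(OC)c2)c(OC)c1 | intermediate
9 | 4-[2,4-dimethoxy-6-(2,4,6-trimethoxyphenoxy)phenoxy]-2,6-dimethoxyphenol (CDE phenol) | COc1cc(OC)c(Oc2cc(OC)cc(OC)c2Oc2cc(OC)c(O)c(OC)c2)c(OC)c1 | intermediate
10 | 2-{4-[2,4-dimethoxy-6-(2,4,6-trimethoxyphenoxy)phenoxy]-2,6-dimethoxyphenoxy}-4,6-dimethoxybenzaldehyde (BCDE aldehyde) | COc1cc(OC)c(Oc2cc(OC)cc(OC)c2Oc2cc(OC)c(Oc3cc(OC)cc(OC)c3C=O)c(OC)c2)c(OC)c1 | intermediate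
11 | 2-{4-[2,4-dimethoxy-6-(2,4,6-trimethoxyphenoxy)phenoxy]-2,6-dimethoxyphenoxy}-4,6-dimethoxyphenyl formate (BCDE aryl formate, not isolated) | COc1cc(OC)c(Oc2cc(OC)cc(OC)c2Oc2cc(OC)c(Oc3cc(OC)cc(OC)c3OC=O)c(OC)c2)c(OC)c1 | intermediate
12 | 2-{4-[2,4-dimethoxy-6-(2,4,6-trimethoxyphenoxy)phenoxy]-2,6-dimethoxyphenoxy}-4,6-dimethoxyphenol (BCDE phenol) | COc1cc(OC)c(Oc2cc(OC)cc(OC)c2Oc2cc(OC)c(Oc3cc(OC)cc(OC)c3O)c(OC)c2)c(OC)c1 | intermediate
13 | 4-hydroxy-6-methyl-2H-pyran-2-one | Cc1cc(O)cc(=O)o1 | starting material
14 | 4-bromo-6-methyl-2H-pyran-2-one | Cc1cc(Br)cc(=O)o1 | intermediate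
15 | 4-(2-{4-[2,4-dimethoxy-6-(2,4,6-trimethoxyphenoxy)phenoxy]-2,6-dimethoxyphenoxy}-4,6-dimethoxyphenoxy)-6-methyl-2H-pyran-2-one | Cc1cc(Oc2c(OC)cc(OC)cc2Oc2c(OC)cc(Oc3c(OC)cc(OC)cc3Oc3c(OC)cc(OC)cc3OC)cc2OC)cc(=O)o1 | intermediate
16 | lithium (3E)-4-(2-{4-[2,4-dimethoxy-6-(2,4,6-trimethoxyphenoxy)phenoxy]-2,6-dimethoxyphenoxy}-4,6-dimethoxyphenoxy)-6-oxohexa-1,3,5-trien-2-olate (ring-opened dienylketene enolate, C-2 and C-5 cis, not isolated) | [Li+].[O-]C(=C)/C=C(\C=C=O)Oc1c(OC)cc(OC)cc1Oc1c(OC)cc(Oc2c(OC)cc(OC)cc2Oc2c(OC)cc(OC)cc2OC)cc1OC | intermediate
17 | 5-(2-{4-[2,4-dimethoxy-6-(2,4,6-trimethoxyphenoxy)phenoxy]-2,6-dimethoxyphenoxy}-4,6-dimethoxyphenoxy)benzene-1,3-diol (nonamethyl pentamer, free hydroxyls at A C-3 and A C-5) | Oc1cc(O)cc(Oc2c(OC)cc(OC)cc2Oc2c(OC)cc(Oc3c(OC)cc(OC)cc3Oc3c(OC)cc(OC)cc3OC)cc2OC)c1 | intermediate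
18 | 5-(2-{4-[2,4-dihydroxy-6-(2,4,6-trihydroxyphenoxy)phenoxy]-2,6-dihydroxyphenoxy}-4,6-dihydroxyphenoxy)benzene-1,3-diol (CNP0018313.0) | Oc1cc(O)cc(Oc2c(O)cc(O)cc2Oc2c(O)cc(Oc3c(O)cc(O)cc3Oc3c(O)cc(O)cc3O)cc2O)c1 | target

## Step count and least certain steps

Total step count: 10. Longest linear sequence: 9 steps (steps 1 to 6, then 8, 9 and 10, from 1 and 2); step 7 is a one-step side branch.

Step 9 (key step). The most likely failure is that the lithiated pyrone opens too slowly on warming. Ring opening has to expel an enolate oxygen from a stabilised, delocalised anion, so bimolecular vinylogous substitution (one anion, or the product resorcinolate, attacking C-4 of a second pyrone and expelling the BCDE phenoxide) or oligomerisation of the ketene could take over. The fallback sets out from 12 and comes back at 18. An Ullmann ether synthesis of 12 with commercial 1-iodo-3,5-dimethoxybenzene (CuI, picolinic acid, K3PO4, DMSO, 100 °C; conditions of the kind used for di-ortho-substituted phenols) would give the undecamethyl pentamer F1. BBr3 in CH2Cl2 would then cleave all eleven methyl ethers to 18. This gives up the pyrone and accepts a hindered aryl coupling, but uses only known reaction types.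

Step 3. The most likely failure is sluggish substitution: the acceptor strength of the formyl group in 6 is lowered by two ortho methoxy donors and the phenoxide of 5 is flanked. Prolonged heating then invites nucleophilic demethylation of the methoxy groups ortho to the formyl group and slow degradation of the aldehyde. The fallback sets out from 5 and comes back at 7. An Ullmann coupling of 5 with commercial 4-bromo-2,6-dimethoxybenzaldehyde (CuI, picolinic acid, K3PO4, DMSO, 90 °C) replaces addition–elimination by copper-mediated substitution at an unhindered para bromide; no new compound arises on this path (F0).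

Step 5. The most likely failure is steric retardation of the addition, since a di-ortho-methoxy phenoxide must reach a carbon next to a formyl group; adventitious hydroxide could then displace the fluoride first. The fallback sets out from 9 and comes back at 10. A two-stage SNAr would use the symmetrical, more electrophilic 2,6-difluoro-4-methoxybenzaldehyde: Cs2CO3 in DMSO at 80 °C should give 2-{4-[2,4-dimethoxy-6-(2,4,6-trimethoxyphenoxy)phenoxy]-2,6-dimethoxyphenoxy}-6-fluoro-4-methoxybenzaldehyde F2. Either fluoride leads to the same product and the new aryloxy donor slows a second substitution. NaOMe in MeOH/THF at 60 °C would then replace the remaining ortho fluoride by methoxide to reach 10.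

Step 10. The most likely failure is incomplete cleavage, because partly deprotected boron-bound intermediates may leave solution in CH2Cl2, combined with oxidative degradation of the free undecaphenol during isolation. The fallback sets out from 17 and comes back at 18. After the BBr3 treatment and methanol quench, the crude material would be peracetylated at once (Ac2O, pyridine) to the undecaacetate F3, a stable compound that can be purified on silica and checked for residual methoxy groups. Acid-catalysed methanolysis (HCl in MeOH, Ar, rt) followed by evaporation would then release 18 without exposing it to base or air.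

## Further compounds

F1 | step 9 | 1-(3,5-dimethoxyphenoxy)-2-{4-[2,4-dimethoxy-6-(2,4,6-trimethoxyphenoxy)phenoxy]-2,6-dimethoxyphenoxy}-4,6-dimethoxybenzene (undecamethyl pentamer) | COc1cc(OC)cc(Oc2c(OC)cc(OC)cc2Oc2c(OC)cc(Oc3c(OC)cc(OC)cc3Oc3c(OC)cc(OC)cc3OC)cc2OC)c1
F0 | step 3 | none | none
F2 | step 5 | 2-{4-[2,4-dimethoxy-6-(2,4,6-trimethoxyphenoxy)phenoxy]-2,6-dimethoxyphenoxy}-6-fluoro-4-methoxybenzaldehyde | COc1cc(OC)c(Oc2cc(OC)cc(OC)c2Oc2cc(OC)c(Oc3cc(OC)cc(F)c3C=O)c(OC)c2)c(OC)c1
F3 | step 10 | undecaacetate of 18 (all eleven hydroxyls as acetates) | CC(=O)Oc1cc(OC(C)=O)cc(Oc2c(OC(C)=O)cc(OC(C)=O)cc2Oc2c(OC(C)=O)cc(Oc3c(OC(C)=O)cc(OC(C)=O)cc3Oc3c(OC(C)=O)cc(OC(C)=O)cc3OC(C)=O)cc2OC(C)=O)c1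
A1 | alternative 1 | 2-{4-[2,4-dimethoxy-6-(2,4,6-trimethoxyphenoxy)phenoxy]-2,6-dimethoxyphenoxy}-6-methoxybenzene-1,4-diol (BCDE hydroquinone, free B C-1 and B C-4 hydroxyls) | Oc1cc(OC)c(O)c(Oc2c(OC)cc(Oc3c(OC)cc(OC)cc3Oc3c(OC)cc(OC)cc3OC)cc2OC)c1
A2 | alternative 1 | 3-{4-[2,4-dimethoxy-6-(2,4,6-trimethoxyphenoxy)phenoxy]-2,6-dimethoxyphenoxy}-4-hydroxy-4-(1-methoxyethenyl)cyclobut-2-en-1-one (racemic) | COC(=C)C1(O)C(Oc2c(OC)cc(Oc3c(OC)cc(OC)cc3Oc3c(OC)cc(OC)cc3OC)cc2OC)=CC1=O
A3 | alternative 2 | pentamethyl pentamer hexaphenol (free hydroxyls at B C-4, C C-2, C C-6, D C-4, E C-2 and E C-6) | COc1cc(OC)cc(Oc2c(OC)cc(O)cc2Oc2c(O)cc(Oc3c(OC)cc(O)cc3Oc3c(O)cc(OC)cc3O)cc2O)c1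
A4 | alternative 2 | pentamethyl pentamer hexacarbaldehyde (formyl groups at B C-4, C C-2, C C-6, D C-4, E C-2 and E C-6) | COc1cc(OC)cc(Oc2c(OC)cc(C=O)cc2Oc2c(C=O)cc(Oc3c(OC)cc(C=O)cc3Oc3c(C=O)cc(OC)cc3C=O)cc2C=O)c1
A5 | alternative 3 | nonamethyl pentamer with free D C-2 and D C-4 hydroxyls | COc1cc(OC)cc(Oc2c(OC)cc(OC)cc2Oc2c(OC)cc(Oc3c(O)cc(O)cc3Oc3c(OC)cc(OC)cc3OC)cc2OC)c1
A6 | alternative 3 | 3-{4-[2-(3,5-dimethoxyphenoxy)-3,5-dimethoxyphenoxy]-3,5-dimethoxyphenoxy}-6-methyl-4-(2,4,6-trimethoxyphenoxy)-2H-pyran-2-one | Cc1cc(Oc2c(OC)cc(OC)cc2OC)c(Oc3cc(OC)c(Oc4cc(OC)cc(OC)c4Oc4cc(OC)cc(OC)c4)c(OC)c3)c(=O)o1
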